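## The problem

Compound 20 is a 1,2,4,5-tetrasubstituted imidazole whose four rings are linked only through single atoms. N1 carries a methyl group, C2 an NH bonded to C4 of a 1-methylimidazole-2,5-dione ring, C4 a 4-methoxybenzyl arm (ring A) and C5 a 3-hydroxy-4,5-dimethoxybenzyl arm (ring B). There is no stereocentre, so the difficulty is regiochemical: two different benzyl groups must sit on adjacent C4 and C5, with the N-methyl group next to the carbon bearing ring B, and alkylation or metalation of a preformed imidazole distinguishes these positions poorly. Any sp3 centre formed on the way (the future C5) may be racemic, because it is flattened when the imidazole aromatises. The imidazoledione is an acylamidine that opens in aqueous base or hot acid and must be attached last; the free 2-aminoimidazole is polar, basic and oxidisable and should appear late; ring B is very electron-rich, and its phenol, flanked by a methoxy group, forbids Lewis-acid ether cleavage and will be acylated by any excess acylating agent. The enabling feature is a hidden amino acid: N1 with its methyl group, C5 and the ring B arm are the nitrogen, α-carbon and side chain of an N-methyl arylalanine, and C4 with the ring A arm is a 4-methoxyphenylacetyl unit standing where the carboxyl group was. C2, N3 and the exocyclic nitrogen are one molecule of cyanamide. Because the acylated nitrogen is tertiary, the amino acid can be activated as a mesoionic oxazolium-5-olate, which lets carboxyl be exchanged for arylacetyl in one operation.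

## Retrosynthesis

Target 20 is first cut at the bond between the exocyclic nitrogen on C2 and C4 of the imidazoledione, giving the 2-aminoimidazole 17 and 1-methylparabanic acid 18. Cutting inside the dione ring would mean building an acylamidine stepwise on a polyfunctional amine. This cut removes the one hydrolytically fragile ring in a single late condensation. The forward reaction must choose the carbonyl next to N–H of 18 and the exocyclic amine of 17, and must tolerate the free phenol; activation of 18 as its O-silyl imidate 19 is meant to secure all three.

Aminoimidazole 17 is opened across N1–C2 and N3–C4 to the α-methylamino ketone 14 (as hydrochloride) and cyanamide 15. The neighbouring pairing, an α-halo ketone with methylguanidine, would leave the position of the N-methyl group open. In 14 the nitrogen already sits on the carbon bearing the ring B arm and the oxygen on the carbon bearing the ring A arm. The precursor is acyclic with one racemic centre. The forward step needs the amine to add to the nitrile near pH 4.5 and the guanidine 16 to close onto the ketone.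

Amino ketone 14 is traced to amido ketone 13 by adding back two 4-methoxyphenylacetyl groups, one on nitrogen and one on the ring B phenol. No skeletal bond is cut. One aqueous acid treatment removes both groups, and the co-product in each case is acid 8, which is extracted from the acidic solution while 14 stays in water.

Amido ketone 13 is cut at the bond between the ketone carbon and the amide-bearing carbon, the future C4–C5 bond, giving acid 7 and anhydride 9. The neighbouring cut, between the ketone and its ring A methylene, would need a benzylic organometallic reagent and a separately N-protected, activated amino acid. The chosen cut uses the carboxyl group as the leaving group and the amide as the activator, and 7 differs from 13 only by CO2 against one arylacetyl group. The forward reaction must C-acylate the münchnone 11 faster than 9 condenses with itself.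

Acid 7 is cut at its amide and aryl ester bonds to amino acid 5 and acid chloride 6. Putting the same acyl group on nitrogen and on the phenol removes the need for a separate protecting group; the phenol is masked only while an acylating agent is present. The forward step is a double acylation in aqueous base.

Amino acid 5 goes back through hydantoin 4 and benzylidene hydantoin 3 to aldehyde 1 and 1-methylhydantoin 2, by cleaving the two ring C–N bonds, adding the alkene and cutting the exocyclic C=C bond. Compound 2 already holds the N-methyl group, the α-carbon and the carboxyl carbon, and 1 is ring B complete with its free phenol. No benzyl ether is carried, so the hydrogenation has nothing to cleave.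

Anhydride 9 is cut at one anhydride C–O bond to acid 8 and acid chloride 6, the acylating agent that step 4 already uses. Dehydrating two molecules of 8 with a carbodiimide is the neighbouring option, but it leaves urea residues in a reagent that the key step uses in excess. The acylation of 8 by 6 gives only a salt that is filtered off.

## Roads not taken

Alternative 1: Ring B itself is cut, at C1'–C6' and C2'–C3', back to a squarate-derived 4-chloro-2,3-dimethoxycyclobutenone A2 and an alkenylstannane A3 that carries the imidazolylmethyl group on its stannylated carbon.
- Forward key step: a zerovalent palladium catalyst (Pd2(dba)3 with tri(2-furyl)phosphine) would couple A2 with A3. The 4-alkenylcyclobutenone would open to a dienylketene and close by 6π electrocyclisation to the phenol A1.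
- Merits: the carbonyl carbon becomes the phenol carbon and the two enol ether carbons become the methoxy carbons, so the 3-hydroxy-4,5-dimethoxy pattern is written without selective demethylation and under neutral conditions.
- Weak points: that pattern can be bought as aldehyde 1, so the step solves a problem that does not exist here. The real problem, the regiodefined 1,4,5-trisubstituted imidazole, is moved unsolved into A3, which also needs a 2-stannylallyl chain and stoichiometric tin. A1 lacks the nitrogen at C2, so metalation and electrophilic amination with the phenol protected would still follow.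
- Comparison: this road is longer by several steps. It is better where ring B analogues with unavailable oxygenation are wanted, and it avoids the hot acid of step 7. The chosen plan sets against it a purchased ring B, an imidazole whose substitution is fixed by acyclic connectivity, and a 2-amino group that arrives with ring closure.

Alternative 2: The cut is the bond between C5 and the benzylic carbon of the ring B arm, made at the carbinol oxidation level.
- Forward key step: the 2-aminoimidazole A4, with C5 free, would react as an ene-guanidine with aldehyde 1 to give carbinol A5. The hydroxyl group would then be removed reductively before condensation with 18.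
- Merits: on paper this is the shortest road. It needs no protecting group, uses the same aldehyde 1, and the position is fixed because only C5 is open.
- Weak points: 1 is electron-rich and a poor electrophile, so the addition is an unfavourable equilibrium. The exocyclic amine of A4 competes for the aldehyde. A5 ionises easily to a stabilised cation that a second molecule of A4 can capture. The deoxygenation must be run on an oxidisable aminoimidazole. A4 is not a catalogue compound and would most naturally be made by an acylation, decarboxylation and cyanamide sequence of the kind used here.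
- Comparison: in step count this alternative is equal or slightly better. The chosen plan sets against it that every carbon–carbon bond is formed irreversibly and in a defined position before the heterocycle exists, and that no labile carbinol is handled.

Alternative 3: The cut is the bond between C4 and the benzylic carbon of the ring A arm.
- Forward key step: under constant-current electrolysis with NiBr2(dme) (a divalent nickel precatalyst) and a bipyridine ligand, the 4-iodoimidazole A6 would couple with the N-hydroxyphthalimide ester A7 of acid 8, losing CO2, to give the dibenzylimidazole A8.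
- Merits: the ring A arm comes from the same acid 8, enters late and could be varied freely. Conditions are mild and no organometallic reagent is needed.
- Weak points: the benzylic radical from A7 is prone to dimerisation and over-reduction. The electron-rich, nitrogen-coordinating iodoimidazole is slow in oxidative addition and liable to protodehalogenation. A6 needs a regioselective synthesis of its own, which is the very problem of the target. A8 still lacks the 2-amino group and carries a benzyl ether, so amination at C2 and deprotection precede the final condensation.
- Comparison: this road is superior in modularity for analogue work. The chosen plan sets against it a shorter sequence from purchased materials, no electrochemical equipment, and the arrival of both arms and the 2-amino group in the two bond-forming events that build the imidazole.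

Key step: step 6

Assumption: (4-methoxyphenyl)acetyl chloride 6 and 1-methylparabanic acid 18 are treated as catalogue compounds, and the alkene geometry of 3 is left open because both isomers are hydrogenated to the same racemic product.

## Route

Step 1
Reactants: 1 3-hydroxy-4,5-dimethoxybenzaldehyde; 2 1-methylhydantoin (1-methylimidazolidine-2,4-dione)
Product: 3 5-(3-hydroxy-4,5-dimethoxybenzylidene)-1-methylimidazolidine-2,4-dione (E/Z mixture)
Conditions: piperidine, 130 °C (sealed tube), Ar; then aq. AcOH
Reagents that add atoms: none
Why: Knoevenagel-type aldol condensation at C5 of the hydantoin with the secondary amine as base and iminium-forming catalyst, the classical entry to N-methyl arylalanines; the meta phenol is not conjugated with the formyl group and should not deactivate it, and both alkene isomers converge in step 2.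

Step 2
Reactants: 3 5-(3-hydroxy-4,5-dimethoxybenzylidene)-1-methylimidazolidine-2,4-dione
Product: 4 5-(3-hydroxy-4,5-dimethoxybenzyl)-1-methylimidazolidine-2,4-dione (racemic)
Conditions: H2 (3 bar), 10% Pd/C, AcOH–MeOH, 40 °C
Reagents that add atoms: none
Why: Heterogeneous catalytic hydrogenation of a conjugated trisubstituted alkene; no benzyl ether or halide is present to be lost, and the new centre is formed racemic, which suffices because it becomes aromatic C5 in step 8.

Step 3
Reactants: 4 5-(3-hydroxy-4,5-dimethoxybenzyl)-1-methylimidazolidine-2,4-dione
Product: 5 N-methyl-3-(3-hydroxy-4,5-dimethoxyphenyl)alanine (racemic)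
Conditions: Ba(OH)2·8H2O, H2O, reflux, Ar; then CO2, filter; crystallise at pH 6
Reagents that add atoms: water, O
Why: Alkaline hydrolysis of a 5-substituted 1-methylhydantoin, in which hydroxide cleaves both acyl–nitrogen bonds of the ring and the liberated carbonate is removed as BaCO3; the phenol is carried as its phenolate under argon and the methyl ethers are inert to base.

Step 4
Reactants: 5 N-methyl-3-(3-hydroxy-4,5-dimethoxyphenyl)alanine; 6 (4-methoxyphenyl)acetyl chloride
Product: 7 N-[(4-methoxyphenyl)acetyl]-N-methyl-3-{3,4-dimethoxy-5-[(4-methoxyphenyl)acetoxy]phenyl}alanine (racemic)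
Conditions: 6 (3 equiv), aq. NaOH (pH 10), THF, 0 °C; then aq. HCl to pH 2
Reagents that add atoms: none
Why: Schotten–Baumann acylation in which excess acid chloride acylates both the secondary amine and the phenolate, as in the N,O-diacylation of tyrosine, while any mixed anhydride at the carboxylate is hydrolysed back; phenol left free would be esterified by 9 at the start of step 6, so incomplete O-acylation does not divert material.

Step 5
Reactants: 8 (4-methoxyphenyl)acetic acid; 6 (4-methoxyphenyl)acetyl chloride
Product: 9 (4-methoxyphenyl)acetic anhydride
Conditions: pyridine (1.0 equiv), Et2O, 0 °C to rt; filter, concentrate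
Reagents that add atoms: none
Why: Acylation of a carboxylic acid by its own acid chloride with pyridine as acid scavenger and acyl-transfer catalyst, the classical preparation of a symmetrical anhydride; pyridine is too weak a base to turn 6 into the arylketene, and the only co-product, pyridinium chloride, precipitates and is filtered off.

Step 6
Reactants: 7 N-[(4-methoxyphenyl)acetyl]-N-methyl-3-{3,4-dimethoxy-5-[(4-methoxyphenyl)acetoxy]phenyl}alanine; 9 (4-methoxyphenyl)acetic anhydride
Product: 13 N-{1-[3,4-dimethoxy-5-((4-methoxyphenyl)acetoxy)phenyl]-4-(4-methoxyphenyl)-3-oxobutan-2-yl}-2-(4-methoxyphenyl)-N-methylacetamide (racemic), via mixed anhydride 10 (not isolated), via münchnone 11 (not isolated), via beta-keto acid 12 (not isolated)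
Conditions: 9 (3 equiv, in portions), Et3N, DMAP (0.2 equiv), THF, 50 °C; then H2O
Reagents that add atoms: none
Why: Dakin–West reaction of an N-acyl-N-alkyl amino acid, run with DMAP as acyl-transfer catalyst, is the closest known reaction type. The carboxylate of 7 is acylated by 9 to the mixed anhydride 10, whose amide oxygen closes onto the activated carbonyl (5-exo-trig) and which loses the α-proton to give the mesoionic oxazolium-5-olate 11; only a tertiary amide can reach this aromatic ylide, so the N-methyl group of the target is an asset here. C4 of 11 is acylated by the N-acylpyridinium ion formed from 9 and DMAP, arylacetate opens the acylated ring, and the β-keto acid 12 loses CO2 to leave ketone 13, whose new bond is the future C4–C5 bond of the imidazole. No ring remains in the product; the oxazolium ring is only a transient activating device. The single stereocentre of 13 arises by uncontrolled protonation and is racemic, which is immaterial because it becomes aromatic C5 in step 8. The selectivity needed is chemoselectivity: C-acylation of 11 must outrun base-induced self-condensation of 9 and acylation at the benzylic carbon of the C2 side chain, for which the high nucleophilicity of the ylide at C4, moderate temperature and portionwise excess of 9 are relied on, while the position of the ketone is fixed by connectivity. Because the N-acyl group, the O-acyl group and the acyl donor are identical, any acyl exchange at nitrogen or at the phenol is degenerate.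

Step 7
Reactants: 13 N-{1-[3,4-dimethoxy-5-((4-methoxyphenyl)acetoxy)phenyl]-4-(4-methoxyphenyl)-3-oxobutan-2-yl}-2-(4-methoxyphenyl)-N-methylacetamide
Product: 14 4-(3-hydroxy-4,5-dimethoxyphenyl)-1-(4-methoxyphenyl)-3-(methylamino)butan-2-one hydrochloride (racemic)
Conditions: 6 M HCl–AcOH (1:1), 100 °C, Ar; Et2O wash; evaporate aqueous phase
Reagents that add atoms: hydrogen chloride, Cl
Why: Acid hydrolysis of the aryl ester and of the α-amido ketone, the classical sequel to a Dakin–West reaction; the neighbouring ketone carbonyl assists cleavage of the tertiary amide, aryl methyl ethers should survive aqueous HCl at this temperature, and protonation of the amine protects the product from self-condensation.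

Step 8
Reactants: 14 4-(3-hydroxy-4,5-dimethoxyphenyl)-1-(4-methoxyphenyl)-3-(methylamino)butan-2-one hydrochloride; 15 cyanamide
Product: 17 2-amino-5-(3-hydroxy-4,5-dimethoxybenzyl)-4-(4-methoxybenzyl)-1-methyl-1H-imidazole, via guanidine 16 (not isolated)
Conditions: H2NCN (10 equiv), H2O–EtOH, pH 4.5 (aq. NaOH), 95 °C; then aq. NaOH to pH 9
Reagents that add atoms: none
Why: Condensation of an α-amino ketone with cyanamide at pH 4–5, the standard 2-aminoimidazole synthesis: the secondary amine adds to the nitrile to give guanidine 16, whose free NH2 condenses with the ketone, and loss of water aromatises the ring. The N-methyl group ends next to the ring B arm because that is the connectivity of 14.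

Step 9
Reactants: 17 2-amino-5-(3-hydroxy-4,5-dimethoxybenzyl)-4-(4-methoxybenzyl)-1-methyl-1H-imidazole; 18 1-methylparabanic acid (1-methylimidazolidine-2,4,5-trione)
Product: 20 4-({5-[(3-hydroxy-4,5-dimethoxyphenyl)methyl]-4-[(4-methoxyphenyl)methyl]-1-methyl-1H-imidazol-2-yl}amino)-1-methyl-1H-imidazole-2,5-dione, via O-silyl imidate 19 (not isolated)
Conditions: 18, BSA, MeCN, 80 °C; evaporate; then 17, toluene, 110 °C; MeOH work-up
Reagents that add atoms: none
Why: Silyl-activated condensation of a heteroaryl amine with an imide carbonyl: BSA converts the N–H lactam of 18 into O-silyl imidate 19, the exocyclic amine of 17 adds to that carbon, and silanolate is expelled to give the conjugated acylamidine. The N-methyl side of 18 cannot be silylated, which directs the amine to C4, and the phenol is silylated only transiently and freed on methanolic work-up.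

## Compound list

1 | 3-hydroxy-4,5-dimethoxybenzaldehyde | O=Cc1cc(O)c(OC)c(OC)c1 | starting material
2 | 1-methylhydantoin (1-methylimidazolidine-2,4-dione) | CN1CC(=O)NC1=O | starting material
3 | 5-(3-hydroxy-4,5-dimethoxybenzylidene)-1-methylimidazolidine-2,4-dione (E/Z mixture, geometry not fixed) | CN1C(=O)NC(=O)C1=Cc1cc(O)c(OC)c(OC)c1 | intermediate
4 | 5-(3-hydroxy-4,5-dimethoxybenzyl)-1-methylimidazolidine-2,4-dione (racemic) | CN1C(=O)NC(=O)C1Cc1cc(O)c(OC)c(OC)c1 | intermediate
5 | N-methyl-3-(3-hydroxy-4,5-dimethoxyphenyl)alanine (racemic) | CNC(Cc1cc(O)c(OC)c(OC)c1)C(=O)O | intermediate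
6 | (4-methoxyphenyl)acetyl chloride | COc1ccc(CC(=O)Cl)cc1 | starting material
7 | N-[(4-methoxyphenyl)acetyl]-N-methyl-3-{3,4-dimethoxy-5-[(4-methoxyphenyl)acetoxy]phenyl}alanine (racemic) | COc1ccc(CC(=O)N(C)C(Cc2cc(OC(=O)Cc3ccc(OC)cc3)c(OC)c(OC)c2)C(=O)O)cc1 | intermediate
8 | (4-methoxyphenyl)acetic acid | COc1ccc(CC(=O)O)cc1 | starting material
9 | (4-methoxyphenyl)acetic anhydride | COc1ccc(CC(=O)OC(=O)Cc2ccc(OC)cc2)cc1 | intermediate
10 | mixed anhydride of 7 with (4-methoxyphenyl)acetic acid (racemic) | COc1ccc(CC(=O)N(C)C(Cc2cc(OC(=O)Cc3ccc(OC)cc3)c(OC)c(OC)c2)C(=O)OC(=O)Cc2ccc(OC)cc2)cc1 | intermediate (not isolated)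
11 | 4-{3,4-dimethoxy-5-[(4-methoxyphenyl)acetoxy]benzyl}-2-(4-methoxybenzyl)-3-methyl-1,3-oxazol-3-ium-5-olate (münchnone) | C[N+]1=C(Cc2ccc(OC)cc2)OC([O-])=C1Cc1cc(OC(=O)Cc2ccc(OC)cc2)c(OC)c(OC)c1 | intermediate (not isolated)
12 | 2-{3,4-dimethoxy-5-[(4-methoxyphenyl)acetoxy]benzyl}-4-(4-methoxyphenyl)-2-{[(4-methoxyphenyl)acetyl](methyl)amino}-3-oxobutanoic acid (racemic) | COc1ccc(CC(=O)N(C)C(Cc2cc(OC(=O)Cc3ccc(OC)cc3)c(OC)c(OC)c2)(C(=O)O)C(=O)Cc2ccc(OC)cc2)cc1 | intermediate (not isolated)
13 | N-{1-[3,4-dimethoxy-5-((4-methoxyphenyl)acetoxy)phenyl]-4-(4-methoxyphenyl)-3-oxobutan-2-yl}-2-(4-methoxyphenyl)-N-methylacetamide (racemic) | COc1ccc(CC(=O)N(C)C(Cc2cc(OC(=O)Cc3ccc(OC)cc3)c(OC)c(OC)c2)C(=O)Cc2ccc(OC)cc2)cc1 | intermediate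
14 | 4-(3-hydroxy-4,5-dimethoxyphenyl)-1-(4-methoxyphenyl)-3-(methylamino)butan-2-one hydrochloride (racemic) | CNC(Cc1cc(O)c(OC)c(OC)c1)C(=O)Cc1ccc(OC)cc1.Cl | intermediate
15 | cyanamide | NC#N | starting material
16 | 1-[1-(3-hydroxy-4,5-dimethoxyphenyl)-4-(4-methoxyphenyl)-3-oxobutan-2-yl]-1-methylguanidine (racemic) | CN(C(N)=N)C(Cc1cc(O)c(OC)c(OC)c1)C(=O)Cc1ccc(OC)cc1 | intermediate (not isolated)
17 | 2-amino-5-(3-hydroxy-4,5-dimethoxybenzyl)-4-(4-methoxybenzyl)-1-methyl-1H-imidazole | COc1ccc(Cc2nc(N)n(C)c2Cc2cc(O)c(OC)c(OC)c2)cc1 | intermediate
18 | 1-methylparabanic acid (1-methylimidazolidine-2,4,5-trione) | CN1C(=O)NC(=O)C1=O | starting material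
19 | 1-methyl-4-(trimethylsilyloxy)-1H-imidazole-2,5-dione | CN1C(=O)N=C(O[Si](C)(C)C)C1=O | intermediate (not isolated)
20 | 4-({5-[(3-hydroxy-4,5-dimethoxyphenyl)methyl]-4-[(4-methoxyphenyl)methyl]-1-methyl-1H-imidazol-2-yl}amino)-1-methyl-1H-imidazole-2,5-dione | COc1ccc(Cc2nc(NC3=NC(=O)N(C)C3=O)n(C)c2Cc2cc(O)c(OC)c(OC)c2)cc1 | target

## Step count and least certain steps

Total step count: 9. Longest linear sequence: 8 (steps 1, 2, 3, 4, 6, 7, 8, 9); step 5 is a one-step branch that supplies the anhydride.

Step 6 (key step). The most likely failure is that base-induced self-condensation of the arylacetic anhydride, through its enolate or ketene, consumes the acyl donor faster than the münchnone is C-acylated. Acylation at the acidic benzylic carbon of the C2 side chain, or dimerisation of the ylide, could also lower the return. The fallback keeps acid 7 and the later steps but forms the other bond to the ketone carbon. Acid 7 would be converted with ethanethiol, a carbodiimide and DMAP into S-ethyl N-[(4-methoxyphenyl)acetyl]-N-methyl-3-{3,4-dimethoxy-5-[(4-methoxyphenyl)acetoxy]phenyl}thioalaninate F1. F1 would then be coupled with commercial 4-methoxybenzylzinc chloride under PdCl2(PPh3)2 (a divalent palladium precatalyst) in a Fukuyama ketone synthesis, which tolerates the amide and the aryl ester. This rejoins the route at 13.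

Step 7. Hot aqueous acid may cleave the hindered tertiary amide incompletely. Prolonged heating risks acid-promoted loss of the central methyl ether of ring B and Friedel–Crafts-type attack of ring B on the protonated ketone. The fallback reaches the same amino ketone without hot acid, setting out from amino acid 5. N-protection with Boc2O and aqueous NaOH, with brief K2CO3/MeOH to cleave any aryl carbonate, would give N-Boc-N-methyl-3-(3-hydroxy-4,5-dimethoxyphenyl)alanine F2. Carbodiimide coupling with N,O-dimethylhydroxylamine would give the Weinreb amide F3. Excess 4-methoxybenzylmagnesium chloride, the first equivalent being spent on the phenol, would give the Boc-protected amino ketone tert-butyl [1-(3-hydroxy-4,5-dimethoxyphenyl)-4-(4-methoxyphenyl)-3-oxobutan-2-yl](methyl)carbamate F4. HCl in dioxane at room temperature would then deliver 14.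

Step 1. The N1-methyl group lowers the acidity and raises the steric demand at C5 of the hydantoin, so the condensation may stall at the aldol stage or be outpaced by degradation of the aldehyde at 130 °C. The fallback replaces the aldol condensation by an olefination. Hydantoin 2 would be brominated at C5 (Br2, AcOH) to 5-bromo-1-methylimidazolidine-2,4-dione F5. An Arbuzov reaction with triethyl phosphite would give diethyl (1-methyl-2,4-dioxoimidazolidin-5-yl)phosphonate F6. A Horner–Wadsworth–Emmons reaction of F6 with aldehyde 1, with enough NaOEt in EtOH to cover the phenol, would return to 3 at room temperature.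

Step 8. Addition of the hindered secondary amine to cyanamide may be slow while cyanamide is lost to hydration and dimerisation, and an upward drift of pH would expose the free amino ketone to self-condensation. The fallback separates guanylation from cyclisation. From 14, treatment with N,N'-di-Boc-N''-triflylguanidine and Et3N in CH2Cl2 would give the protected guanidine N,N'-bis(tert-butoxycarbonyl)-N''-[1-(3-hydroxy-4,5-dimethoxyphenyl)-4-(4-methoxyphenyl)-3-oxobutan-2-yl]-N''-methylguanidine F7. Trifluoroacetic acid would then remove both carbamates and drive cyclodehydration, returning to 17 after neutralisation.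

Step 4. Partial hydrolysis of the aryl ester under the aqueous basic conditions may leave a mixture of mono- and diacylated acids that is tedious to purify. The fallback gives up the ester deliberately. After the acylation, the aryl ester of 7 would be saponified in the same flask (1 M NaOH, room temperature) to the single compound N-[(4-methoxyphenyl)acetyl]-N-methyl-3-(3-hydroxy-4,5-dimethoxyphenyl)alanine F8. F8 would be submitted to the conditions of step 6 with one further equivalent of 9, so that the phenol is esterified in the flask before the münchnone forms. The sequence rejoins at 13.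

## Further compounds

F1 | step 6 | S-ethyl N-[(4-methoxyphenyl)acetyl]-N-methyl-3-{3,4-dimethoxy-5-[(4-methoxyphenyl)acetoxy]phenyl}thioalaninate (racemic) | COc1ccc(CC(=O)N(C)C(Cc2cc(OC(=O)Cc3ccc(OC)cc3)c(OC)c(OC)c2)C(=O)SCC)cc1
F2 | step 7 | N-(tert-butoxycarbonyl)-N-methyl-3-(3-hydroxy-4,5-dimethoxyphenyl)alanine (racemic) | CN(C(=O)OC(C)(C)C)C(Cc1cc(O)c(OC)c(OC)c1)C(=O)O
F3 | step 7 | tert-butyl {3-(3-hydroxy-4,5-dimethoxyphenyl)-1-[methoxy(methyl)amino]-1-oxopropan-2-yl}(methyl)carbamate (racemic) | CON(C)C(=O)C(Cc1cc(O)c(OC)c(OC)c1)N(C)C(=O)OC(C)(C)C
F4 | step 7 | tert-butyl [1-(3-hydroxy-4,5-dimethoxyphenyl)-4-(4-methoxyphenyl)-3-oxobutan-2-yl](methyl)carbamate (racemic) | COc1ccc(CC(=O)C(Cc2cc(O)c(OC)c(OC)c2)N(C)C(=O)OC(C)(C)C)cc1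
F5 | step 1 | 5-bromo-1-methylimidazolidine-2,4-dione (racemic) | CN1C(Br)C(=O)NC1=O
F6 | step 1 | diethyl (1-methyl-2,4-dioxoimidazolidin-5-yl)phosphonate (racemic) | CCOP(=O)(OCC)C1N(C)C(=O)NC1=O
F7 | step 8 | N,N'-bis(tert-butoxycarbonyl)-N''-[1-(3-hydroxy-4,5-dimethoxyphenyl)-4-(4-methoxyphenyl)-3-oxobutan-2-yl]-N''-methylguanidine (racemic) | COc1ccc(CC(=O)C(Cc2cc(O)c(OC)c(OC)c2)N(C)C(=NC(=O)OC(C)(C)C)NC(=O)OC(C)(C)C)cc1
F8 | step 4 | N-[(4-methoxyphenyl)acetyl]-N-methyl-3-(3-hydroxy-4,5-dimethoxyphenyl)alanine (racemic) | COc1ccc(CC(=O)N(C)C(Cc2cc(O)c(OC)c(OC)c2)C(=O)O)cc1
A1 | alternative 1 | 5-(3-hydroxy-4,5-dimethoxybenzyl)-4-(4-methoxybenzyl)-1-methyl-1H-imidazole | COc1ccc(Cc2ncn(C)c2Cc2cc(O)c(OC)c(OC)c2)cc1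
A2 | alternative 1 | 4-chloro-2,3-dimethoxycyclobut-2-en-1-one (racemic) | COC1=C(OC)C(Cl)C1=O
A3 | alternative 1 | 4-(4-methoxybenzyl)-1-methyl-5-[2-(tributylstannyl)prop-2-en-1-yl]-1H-imidazole | COc1ccc(Cc2ncn(C)c2CC(=C)[Sn](CCCC)(CCCC)CCCC)cc1
A4 | alternative 2 | 2-amino-4-(4-methoxybenzyl)-1-methyl-1H-imidazole | COc1ccc(Cc2cn(C)c(N)n2)cc1
A5 | alternative 2 | [2-amino-4-(4-methoxybenzyl)-1-methyl-1H-imidazol-5-yl](3-hydroxy-4,5-dimethoxyphenyl)methanol (racemic) | COc1ccc(Cc2nc(N)n(C)c2C(O)c2cc(O)c(OC)c(OC)c2)cc1
A6 | alternative 3 | 5-(3-benzyloxy-4,5-dimethoxybenzyl)-4-iodo-1-methyl-1H-imidazole | Cn1cnc(I)c1Cc1cc(OCc2ccccc2)c(OC)c(OC)c1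
A7 | alternative 3 | 1,3-dioxoisoindolin-2-yl (4-methoxyphenyl)acetate | COc1ccc(CC(=O)ON2C(=O)c3ccccc3C2=O)cc1
A8 | alternative 3 | 5-(3-benzyloxy-4,5-dimethoxybenzyl)-4-(4-methoxybenzyl)-1-methyl-1H-imidazole | COc1ccc(Cc2ncn(C)c2Cc2cc(OCc3ccccc3)c(OC)c(OC)c2)cc1
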